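**Plan**
- Retrosynthesis: the two benzyl ethers and the 3-O-methyl group are removed first, and the pyranone is traced back through a flavan-3,4-diol to a 2H-chromene (C3=C4).
- The chromene is cut at C4–C4a and at O1–C2, which leads to an aryl 1-arylpropargyl ether. This works because ring A has oxygen on every carbon except one, and that single C–H carbon (the future C4a) sits ortho to the oxygen that becomes O1, so the propargyl unit can only migrate there and ring C then closes by oxa-6π electrocyclisation.
- The ether is cut at its O–CH bond into a penta-oxygenated phenol (from 2,6-dimethoxyphenol) and a propargylic alcohol (from 4-(benzyloxy)benzaldehyde and ethynylmagnesium bromide).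
- Forward: ring A is fully oxygenated, ring B is attached through the ether oxygen, the pyran ring closes in the rearrangement cascade, and the ring is then oxidised to the 3-methoxy-pyranone before global debenzylation.
- Stereochemistry: the target is achiral; C2 (and C3, C4 of the diol) arise racemic and are erased on aromatisation of ring C.

Key step: step 8

Remark: compounds 11–19 that carry stereocentres are racemic; wedged SMILES for 17 and 18 show relative configuration only.

**Route**

Step 1
Reactants: 1 2,6-dimethoxyphenol
Product: 2 2-(benzyloxy)-1,3-dimethoxybenzene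
Conditions: BnBr, K2CO3, DMF, 60 °C
Reagents that add atoms: benzyl bromide, BrCc1ccccc1
Why: Williamson O-alkylation of the phenoxide, the only nucleophilic site in 1, with a reactive benzylic halide.

Step 2
Reactants: 2 2-(benzyloxy)-1,3-dimethoxybenzene
Product: 4 3-(benzyloxy)-2,4-dimethoxybenzaldehyde, via iminium chloride 3 (not isolated)
Conditions: POCl3, DMF, 0 → 80 °C; then ice–water
Reagents that add atoms: N,N-dimethylformamide, CN(C)C=O; water, O
Why: Vilsmeier–Haack formylation, which should attack para to one methoxy group and ortho to the other as it does in 1,2,3-trimethoxybenzene, because the twisted central alkoxy group activates its own para position only weakly.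

Step 3
Reactants: 4 3-(benzyloxy)-2,4-dimethoxybenzaldehyde
Product: 5 3-(benzyloxy)-5-bromo-2,4-dimethoxybenzaldehyde
Conditions: NBS, DMF, rt
Reagents that add atoms: N-bromosuccinimide, O=C1CCC(=O)N1Br
Why: electrophilic aromatic bromination at C5, which is ortho to the 4-methoxy and para to the 2-methoxy group and meta to the formyl group, whereas C6 is deactivated by the adjacent formyl group.

Step 4
Reactants: 5 3-(benzyloxy)-5-bromo-2,4-dimethoxybenzaldehyde
Product: 6 3-(benzyloxy)-2,4,5-trimethoxybenzaldehyde
Conditions: NaOMe, CuBr (cat.), EtOAc (cat.), MeOH–DMF, reflux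
Reagents that add atoms: sodium methoxide, C[O-].[Na+]
Why: copper-catalysed Ullmann-type methanolysis of an aryl bromide with an ester cocatalyst, a reaction known to tolerate non-enolisable benzaldehydes, which are masked reversibly as hemiacetal salts in the medium.

Step 5
Reactants: 6 3-(benzyloxy)-2,4,5-trimethoxybenzaldehyde
Product: 8 3-(benzyloxy)-2,4,5-trimethoxyphenol, via aryl formate 7 (not isolated)
Conditions: mCPBA, CH2Cl2, 0 °C → rt; then Et3N (cat.), MeOH, rt, argon
Reagents that add atoms: 3-chloroperoxybenzoic acid, O=C(OO)c1cccc(Cl)c1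
Why: Dakin-type Baeyer–Villiger oxidation, in which the electron-rich aryl group (ortho and para methoxy) should migrate in preference to hydride to give the aryl formate, which is cleaved by methanolysis in the same flask.

Step 6
Reactants: 9 4-(benzyloxy)benzaldehyde; 10 ethynylmagnesium bromide
Product: 11 rac-1-[4-(benzyloxy)phenyl]prop-2-yn-1-ol
Conditions: THF, 0 °C → rt; then sat. aq NH4Cl
Reagents that add atoms: none
Why: 1,2-addition of an alkynyl Grignard reagent to an aromatic aldehyde; the new carbinol centre is formed racemic and needs no control.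

Step 7
Reactants: 8 3-(benzyloxy)-2,4,5-trimethoxyphenol; 11 rac-1-[4-(benzyloxy)phenyl]prop-2-yn-1-ol
Product: 12 rac-1-(benzyloxy)-3-({1-[4-(benzyloxy)phenyl]prop-2-yn-1-yl}oxy)-2,5,6-trimethoxybenzene
Conditions: PPh3, DIAD, THF, 0 °C → rt
Reagents that add atoms: none
Why: Mitsunobu etherification, in which the phenol is acidic enough to protonate the betaine and the phenoxide displaces the oxyphosphonium group at the secondary propargylic carbon; as the alcohol is racemic the stereochemical course is immaterial.

Step 8
Reactants: 12 rac-1-(benzyloxy)-3-({1-[4-(benzyloxy)phenyl]prop-2-yn-1-yl}oxy)-2,5,6-trimethoxybenzene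
Product: 16 rac-7-(benzyloxy)-2-[4-(benzyloxy)phenyl]-5,6,8-trimethoxy-2H-chromene, via allenyl dienone 13 (not isolated), via allenyl phenol 14 (not isolated), via oxatriene 15 (not isolated)
Conditions: PhNEt2 (degassed), 180 °C, argon
Reagents that add atoms: none
Why: On heating, the ether should undergo a concerted aromatic propargyl Claisen ([3,3]) shift that bonds the alkyne terminus to the one unsubstituted ortho carbon (future C4a) and gives allenyl dienone 13, which the amine solvent tautomerises to allenyl phenol 14; a 1,5-shift of the phenolic hydrogen to the central allene carbon then gives oxatriene 15 with its side chain syn to the carbonyl oxygen. The closest known reaction type is the thermal conversion of aryl propargyl ethers, 1-aryl-substituted ones included, into 2H-chromenes in N,N-dialkylanilines. The pyran ring, the only ring formed, closes by thermal disrotatory oxa-6π electrocyclisation of 15 in which O1 bonds to C2, driven by the return of ring A to aromaticity. C2 is the only new stereocentre; no element controls it, it forms racemic, and it is removed when the ring is oxidised in step 10. The step needs regioselectivity and a pericyclic course in preference to C–O ionisation: the first follows from the methoxy group on the other ortho carbon, since a shift to that carbon gives a dienone that cannot enolise and can only revert, and the second is favoured by an apolar solvent of low basicity that disfavours charge separation and by the acceleration that the 1-aryl substituent lends to the [3,3] shift, which should allow a temperature below that needed for unsubstituted propargyl ethers.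

Step 9
Reactants: 16 rac-7-(benzyloxy)-2-[4-(benzyloxy)phenyl]-5,6,8-trimethoxy-2H-chromene
Product: 17 rac-(2R,3S,4S)-7-(benzyloxy)-2-[4-(benzyloxy)phenyl]-5,6,8-trimethoxy-3,4-dihydro-2H-chromene-3,4-diol
Conditions: OsO4 (cat.), NMO, acetone–H2O, rt
Reagents that add atoms: osmium tetroxide, O=[Os](=O)(=O)=O; N-methylmorpholine N-oxide, C[N+]1([O-])CCOCC1; water, O
Why: Upjohn dihydroxylation of the cis-disubstituted styrene-type C3=C4 bond; syn addition on the face opposite the 2-aryl group should give the 2,3-trans-3,4-cis diol, a configuration of no consequence because step 10 removes all three centres.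

Step 10
Reactants: 17 rac-(2R,3S,4S)-7-(benzyloxy)-2-[4-(benzyloxy)phenyl]-5,6,8-trimethoxy-3,4-dihydro-2H-chromene-3,4-diol
Product: 20 7-(benzyloxy)-2-[4-(benzyloxy)phenyl]-3-hydroxy-5,6,8-trimethoxy-4H-chromen-4-one, via trans-dihydroflavonol 18 (not isolated), via flavan-3,4-dione 19 (not isolated)
Conditions: IBX (2.5 equiv), DMSO, rt → 40 °C
Reagents that add atoms: none
Why: IBX oxidation of a vicinal diol to the 1,2-diketone without C–C cleavage, the benzylic C4 hydroxyl reacting first; the 3,4-dione then enolises through its acidic C2–H to the aromatic 3-hydroxy-pyranone.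

Step 11
Reactants: 20 7-(benzyloxy)-2-[4-(benzyloxy)phenyl]-3-hydroxy-5,6,8-trimethoxy-4H-chromen-4-one
Product: 21 7-(benzyloxy)-2-[4-(benzyloxy)phenyl]-3,5,6,8-tetramethoxy-4H-chromen-4-one
Conditions: MeI, K2CO3, acetone, reflux
Reagents that add atoms: iodomethane, CI
Why: Williamson methylation of the acidic 3-hydroxyl, the only free hydroxyl group in 20.

Step 12
Reactants: 21 7-(benzyloxy)-2-[4-(benzyloxy)phenyl]-3,5,6,8-tetramethoxy-4H-chromen-4-one
Product: 22 7-hydroxy-2-(4-hydroxyphenyl)-3,5,6,8-tetramethoxy-4H-chromen-4-one
Conditions: H2 (1 atm), 10% Pd/C (palladium on carbon), EtOAc–MeOH, rt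
Reagents that add atoms: none
Why: catalytic hydrogenolysis of both benzyl aryl ethers, under which the aryl methyl ethers and the tetrasubstituted, conjugated C2=C3 bond of the pyranone should remain untouched.

**Compound list**

1 | 2,6-dimethoxyphenol | COc1cccc(OC)c1O | starting material
2 | 2-(benzyloxy)-1,3-dimethoxybenzene | COc1cccc(OC)c1OCc1ccccc1 | intermediate
3 | N-{[3-(benzyloxy)-2,4-dimethoxyphenyl]methylidene}-N-methylmethanaminium chloride | C[N+](C)=Cc1ccc(OC)c(OCc2ccccc2)c1OC.[Cl-] | intermediate
4 | 3-(benzyloxy)-2,4-dimethoxybenzaldehyde | COc1ccc(C=O)c(OC)c1OCc1ccccc1 | intermediate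
5 | 3-(benzyloxy)-5-bromo-2,4-dimethoxybenzaldehyde | COc1c(Br)cc(C=O)c(OC)c1OCc1ccccc1 | intermediate
6 | 3-(benzyloxy)-2,4,5-trimethoxybenzaldehyde | COc1cc(C=O)c(OC)c(OCc2ccccc2)c1OC | intermediate
7 | 3-(benzyloxy)-2,4,5-trimethoxyphenyl formate | COc1cc(OC=O)c(OC)c(OCc2ccccc2)c1OC | intermediate
8 | 3-(benzyloxy)-2,4,5-trimethoxyphenol | COc1cc(O)c(OC)c(OCc2ccccc2)c1OC | intermediate
9 | 4-(benzyloxy)benzaldehyde | O=Cc1ccc(OCc2ccccc2)cc1 | starting material
10 | ethynylmagnesium bromide | C#C[Mg]Br | starting material
11 | rac-1-[4-(benzyloxy)phenyl]prop-2-yn-1-ol | C#CC(O)c1ccc(OCc2ccccc2)cc1 | intermediate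
12 | rac-1-(benzyloxy)-3-({1-[4-(benzyloxy)phenyl]prop-2-yn-1-yl}oxy)-2,5,6-trimethoxybenzene | C#CC(Oc1cc(OC)c(OC)c(OCc2ccccc2)c1OC)c1ccc(OCc2ccccc2)cc1 | intermediate
13 | 3-(benzyloxy)-6-{3-[4-(benzyloxy)phenyl]propa-1,2-dien-1-yl}-2,4,5-trimethoxycyclohexa-2,4-dien-1-one (mixture of stereoisomers) | O=C1C(OC)=C(OCc2ccccc2)C(OC)=C(OC)C1C=C=Cc1ccc(OCc2ccccc2)cc1 | intermediate
14 | 3-(benzyloxy)-6-{3-[4-(benzyloxy)phenyl]propa-1,2-dien-1-yl}-2,4,5-trimethoxyphenol (racemic allene) | Oc1c(OC)c(OCc2ccccc2)c(OC)c(OC)c1C=C=Cc1ccc(OCc2ccccc2)cc1 | intermediate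
15 | (6Z)-3-(benzyloxy)-6-{3-[4-(benzyloxy)phenyl]prop-2-en-1-ylidene}-2,4,5-trimethoxycyclohexa-2,4-dien-1-one (side chain syn to the carbonyl; styryl double bond geometry not defined) | C(=C/C=C1\C(=O)C(OC)=C(OCc2ccccc2)C(OC)=C1OC)c1ccc(OCc2ccccc2)cc1 | intermediate
16 | rac-7-(benzyloxy)-2-[4-(benzyloxy)phenyl]-5,6,8-trimethoxy-2H-chromene | COc1c(OCc2ccccc2)c(OC)c2c(c1OC)C=CC(c1ccc(OCc3ccccc3)cc1)O2 | intermediate
17 | rac-(2R,3S,4S)-7-(benzyloxy)-2-[4-(benzyloxy)phenyl]-5,6,8-trimethoxy-3,4-dihydro-2H-chromene-3,4-diol (2,3-trans-3,4-cis) | COc1c(OCc2ccccc2)c(OC)c2c(c1OC)[C@H](O)[C@H](O)[C@@H](c1ccc(OCc3ccccc3)cc1)O2 | intermediate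
18 | rac-(2R,3R)-7-(benzyloxy)-2-[4-(benzyloxy)phenyl]-3-hydroxy-5,6,8-trimethoxy-2,3-dihydro-4H-chromen-4-one (2,3-trans) | COc1c(OCc2ccccc2)c(OC)c2c(c1OC)C(=O)[C@H](O)[C@@H](c1ccc(OCc3ccccc3)cc1)O2 | intermediate
19 | rac-7-(benzyloxy)-2-[4-(benzyloxy)phenyl]-5,6,8-trimethoxy-2H-chromene-3,4-dione | COc1c(OCc2ccccc2)c(OC)c2c(c1OC)C(=O)C(=O)C(c1ccc(OCc3ccccc3)cc1)O2 | intermediate
20 | 7-(benzyloxy)-2-[4-(benzyloxy)phenyl]-3-hydroxy-5,6,8-trimethoxy-4H-chromen-4-one | COc1c(OCc2ccccc2)c(OC)c2oc(-c3ccc(OCc4ccccc4)cc3)c(O)c(=O)c2c1OC | intermediate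
21 | 7-(benzyloxy)-2-[4-(benzyloxy)phenyl]-3,5,6,8-tetramethoxy-4H-chromen-4-one | COc1c(OCc2ccccc2)c(OC)c2oc(-c3ccc(OCc4ccccc4)cc3)c(OC)c(=O)c2c1OC | intermediate
22 | 7-hydroxy-2-(4-hydroxyphenyl)-3,5,6,8-tetramethoxy-4H-chromen-4-one | COc1c(O)c(OC)c2oc(-c3ccc(O)cc3)c(OC)c(=O)c2c1OC | target

**Step count**
Total: 12 steps. Longest linear sequence: 11 steps (1 → 2 → 4 → 5 → 6 → 8 → 12 → 16 → 17 → 20 → 21 → 22); step 6 is a one-step side branch.

**Steps most likely to fail**

Step 8. The benzylic, propargylic C–O bond carries a 4-alkoxyphenyl group and an electron-rich aryloxy leaving group, so ionisation at 180 °C may compete with the concerted shift and lead to loss of the phenol or to recombination at carbon without ring closure. In that case the same ether 12 would be cyclised at room temperature by π-acid catalysis with Ph3PAuNTf2 (monovalent gold, catalytic) in CH2Cl2. The catalyst activates the alkyne for 6-endo-dig attack by the free ortho carbon of ring A, and protodeauration should give chromene 16 directly, where the route is rejoined. No compound outside the list arises (F0).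

Step 10. The one-flask double oxidation may suffer from glycol cleavage between C3 and C4, from further oxidation of the electron-rich flavonol enol, or from stopping at the hydroxy ketone stage. The oxidation would then be split into two operations starting from diol 17. DDQ in CH2Cl2–dioxane at room temperature should dehydrogenate only the activated benzylic C4 carbinol, and trans-dihydroflavonol 18 would be isolated. I2 with KOAc in hot AcOH would then oxidise the enediol tautomer of 18 to flavonol 20, where the route is rejoined. No compound outside the list arises (F0).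

Step 7. The oxyphosphonium intermediate of the electron-rich propargylic alcohol may ionise and be captured by the hydrazide nitrogen, or the coupling may stall with the ortho-substituted phenol. Alcohol 11 would then be acetylated (Ac2O, Et3N, DMAP, CH2Cl2) to rac-1-[4-(benzyloxy)phenyl]prop-2-yn-1-yl acetate F1. F1 would be coupled with phenol 8 by copper-catalysed propargylic substitution ((CuOTf)2·C6H6 as a source of monovalent copper, i-Pr2NEt, THF, 0 °C), which proceeds through a copper acetylide and allenylidene and delivers the phenoxide to the propargylic carbon. This gives ether 12, where the route is rejoined.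

**Further compounds**
F0 | step 8 | none | none
F0 | step 10 | none | none
F1 | step 7 | rac-1-[4-(benzyloxy)phenyl]prop-2-yn-1-yl acetate | C#CC(OC(C)=O)c1ccc(OCc2ccccc2)cc1
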